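Start from the larch run, and ask what a day takes out of a charge rather than what share of it a day converts.

| flask | solid substrate | coupling partner | remark | time |
|---|---|---|---|---|
| larch | 0.33 M | 0.36 M | run made earlier |  |
| Tuesday's | 0.30 M | 0.360 M |  | 12 d |
| Monday's | 1.2 M | 0.800 M |  | 12 d |

- larch (time / d: target / %, solid substrate / %): 0.333: 0.4, 96.2; 0.500: 1.1, 95.6; 0.833: 2.8, 91.7; 1.25: 5.7, 88.7; 1.67: 7.9, 85.1; 3.00: 17.3, 73.0; 4.00: 24.1, 64.7

(each reading ± 0.5 percentage points)

- what was read earlier has a scatter of 0.5 percentage points, one standard deviation
- at the start none of the solid substrate is in solution
- what has only dissolved of solid substrate counts as not reacted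
- a reading or a percentage of target counts all its forms, free or not

* the winner by amount of target, in percent of the solid substrate charged; "neither" if no more than 2 percentage points parts them (Tuesday's / Monday's / neither)
* how much target is there at the end, in percent of the solid substrate charged: Tuesday's
* how much target is there at the end, in percent of the solid substrate charged: Monday's

Between 1.67 d and 4.00 d target rose by 0.0695 d⁻¹ of the larch charge; this fraction of the larch charge per day is the daily take, a zero-order rate, and the line behind it started after a lag of 0.534 d. I multiplied the take by the time after the lag and by the larch charge over the flask's own charge, which gave 87.7% for Tuesday's and 21.9% for Monday's.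

My second way used the other column: solid substrate fell by 0.0859 d⁻¹ of the larch charge, and I treated the gap between solid lost and target, 11.2% at the last reading, as a small correction. That fall would empty Tuesday's charge in 10.6 d, less than the time allowed, so subtracting the rescaled gap gave 87.7%, the figure of the first way, but both ways lean on the last target reading, so I did not count this as a firm check. For Monday's it gave 25.3%, and here the second way cheated, since it froze a gap that had widened from 7.00% to 11.2%. The same frozen gap stood in Tuesday's figure, so I committed to a little under 87.7% there, and to 21.9% or somewhat above for Monday's, whose partner charge exceeds the larch one.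

The forecast named Tuesday's, with 78% and 30%, saying “Monday's gains little from extra solid”; its Tuesday figure lies lower than my 87.7% and its Monday figure higher than my 21.9%.

The flasks gave Tuesday's as the winner, with 82.6% against 27.0%, so the forecast held.

    solid substrate ⇌ dissolved substrate, rate k1*(cs1 - [dissolved substrate]) while solid is left; crystals form when [dissolved substrate] > cs1 (solubility = 0.110 M, k = 2.00 × 10⁻⁴ min⁻¹)
    dissolved substrate + coupling partner ⇌ target (K = 69.0 M⁻¹, k = 0.00260 M⁻¹ min⁻¹)
    solid product ⇌ target, rate k3*(cs3 - [target]) while solid is left; crystals form when [target] > cs3 (solubility = 8.00 mM, k = 0.0610 min⁻¹)
    2 solid substrate → self-condensation product (k = 9.70 × 10⁻⁶ M⁻¹ min⁻¹)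

Tuesday's ended 5.1 percentage points under the take's figure, holding 13.6% as dissolved substrate at 12.0 d. At that time in Tuesday's the coupling step by itself, both ways together, had a relaxation half-life of 1.10 d, short against the 12 d of the run. In the neighbour with Tuesday's partner charge and 1.2 M of solid substrate, the take gives 21.9%, and the flask gave 20.6%.

All runs come from a simulation from invented constants; scatter was added.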